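**Plan**

1. Retrosynthesis: the C8–Cl and C7–OH groups come from trans opening of a 7,8-epoxide, the epoxide from the C7=C8 alkene of a cis-5,6-diol. The carbocycle (ring B: C4a, C5, C6, C7, C8, C8a) is then cut at C8a–C8 and at C5–C6.
2. Enabling feature: on the pyranone (ring A) the formyl carbon C5 sits on C4a, next to C8a, a vinylogous acyl carbon that can carry iodide. C5/C4a/C8a is thus a 1,3-bis-electrophile, matched by a three-carbon 1,3-bis-nucleophile C6–C7–C8, an (E)-γ-silyloxyallyl 1,1-diboronate.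
3. Forward: the arylpropanoic acid (ring C) is converted into an acylketene and annulated with an enaminal to ring A with C5 in place. Zincation and iodination functionalise C8a. The diboron reagent is made in two steps.
4. One flask closes ring B: allylboration forms C5–C6 and turns the second boron into a Z-alkenylboronate on C8, which closes C8a–C8 by Suzuki–Miyaura coupling. Desilylation, epoxidation and chloride opening finish the target.
5. Stereochemistry: C5 from the chiral phosphoric acid; C6 from the E-enol ether geometry (anti adduct = cis in the ring); C7 and C8 from hydroxyl-directed epoxidation syn to the diol and SN2 inversion at C8 by chloride.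

Key step: step 7

Assumption: with this heteroaryl aldehyde the (R)-enantiomer of the phosphoric acid TRIP attacks the Re face of the formyl group, as it does with aryl aldehydes; if the sense is reversed, the (S)-acid is used.

Abbreviations: TBS = tert-butyldimethylsilyl; Bpin = 4,4,5,5-tetramethyl-1,3,2-dioxaborolan-2-yl; TMP = 2,2,6,6-tetramethylpiperidin-1-yl; TRIP = 3,3'-bis(2,4,6-triisopropylphenyl)-1,1'-binaphthyl-2,2'-diyl hydrogen phosphate.

**Route**

Step 1
Reactants: 1 3-(3-hydroxy-4-methoxyphenyl)propanoic acid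
Product: 3 3-[3-(TBSO)-4-methoxyphenyl]propanoic acid, via silyl ester 2 (not isolated)
Conditions: TBSCl, imidazole, DMF, 20 °C; then AcOH, THF–H2O
Reagents that add atoms: TBSCl, CC(C)(C)[Si](C)(C)Cl
Why: Silylation of both acidic hydroxyl groups followed by selective hydrolysis of the labile silyl ester (standard phenol protection) keeps the phenol out of the acylation, metalation and coupling steps.

Step 2
Reactants: 3 3-[3-(TBSO)-4-methoxyphenyl]propanoic acid; 4 Meldrum's acid (2,2-dimethyl-1,3-dioxane-4,6-dione)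
Product: 5 5-{3-[3-(TBSO)-4-methoxyphenyl]-1-hydroxypropylidene}-2,2-dimethyl-1,3-dioxane-4,6-dione
Conditions: DCC, DMAP, CH2Cl2, 0 → 20 °C
Reagents that add atoms: none
Why: Carbodiimide-mediated C-acylation of Meldrum's acid under DMAP catalysis is the standard entry to acyl Meldrum's acids, which are masked acylketenes.

Step 3
Reactants: 5 acyl Meldrum's acid; 6 (E)-3-(dimethylamino)prop-2-enal
Product: 9 6-{2-[3-(TBSO)-4-methoxyphenyl]ethyl}-4-oxo-4H-pyran-3-carbaldehyde, via acylketene 7 (not isolated), via C-acylated enaminal 8 (not isolated)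
Conditions: toluene, 110 °C (N2 sweep); then AcOH, 60 °C
Reagents that add atoms: none
Why: Thermal retro-[4+2] fragmentation of 5 releases the acylketene, which C-acylates the nucleophilic α-carbon of the enaminal, and the distal enol oxygen then closes ring A by addition–elimination with loss of dimethylamine (acylketene–enamine γ-pyrone annulation), placing the formyl carbon (future C5) on the future C4a.

Step 4
Reactants: 9 pyranone aldehyde
Product: 11 6-{2-[3-(TBSO)-4-methoxyphenyl]ethyl}-2-iodo-4-oxo-4H-pyran-3-carbaldehyde, via pyranonylzinc chloride 10 (not isolated)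
Conditions: TMPZnCl·LiCl, THF, 20 °C; then I2, 0 °C
Reagents that add atoms: iodine, II
Why: Directed zincation with the aldehyde-tolerant amide base removes the most acidic ring proton, at the future C8a between the ring oxygen and the formyl-bearing carbon (as at position 2 of chromones), and iodolysis of the C–Zn bond gives the vinylogous acyl iodide.

Step 5
Reactants: 12 tris(Bpin)methane; 13 (tert-butyldimethylsilyloxy)acetaldehyde
Product: 15 2,2'-[3-(TBSO)prop-1-ene-1,1-diyl]bis(4,4,5,5-tetramethyl-1,3,2-dioxaborolane), via lithium triborylmethanide 14 (not isolated)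
Conditions: LiTMP, THF, 0 °C; then 13, −78 → 20 °C
Reagents that add atoms: none
Why: Boron–Wittig olefination, in which the boron-stabilised carbanion adds to the aldehyde and syn-elimination of a boron–oxygen unit gives the 1,1-diborylalkene.

Step 6
Reactants: 15 1,1-diborylalkene
Product: 16 2,2'-[(2E)-3-(TBSO)prop-2-ene-1,1-diyl]bis(4,4,5,5-tetramethyl-1,3,2-dioxaborolane)
Conditions: [Ir(cod)(PPh2Me)2]PF6 (3 mol %, H2-activated), THF, 20 °C
Reagents that add atoms: none
Why: Cationic iridium hydride isomerisation of an allyl silyl ether to the (E)-silyl enol ether (1,3-hydrogen shift through a π-allyl hydride), a transposition known for γ-boryl allyl silyl ethers, moves the double bond off the diboryl carbon and sets the E geometry that later fixes C6.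

Step 7
Reactants: 11 iodo aldehyde; 16 (E)-γ-silyloxyallyl 1,1-diboronate
Product: 19 (5S,6R)-6-(TBSO)-2-{2-[3-(TBSO)-4-methoxyphenyl]ethyl}-5-hydroxy-5,6-dihydro-4H-chromen-4-one, via O-boryl adduct 17 (not isolated), via alkenylboronate 18 (not isolated)
Conditions: 16 (1.2 equiv), (R)-TRIP (10 mol %), 4 Å MS, toluene, −20 °C; then Pd(PPh3)4 (5 mol %), aq. K3PO4, THF, 40 °C
Reagents that add atoms: none
Why: Proposed new method: the phosphoric acid hydrogen-bonds to one boronate oxygen of 16 and to the formyl group of 11, and a closed chair transition state transfers the allyl unit with transposition, so that C6 bonds to the formyl carbon C5 while the double bond moves to C7=C8 and the spectator boron ends on C8 of a (Z)-alkenylboronate (17, then 18 after hydrolysis of the O–B bond); zerovalent palladium then inserts into the C8a–I bond, the alkenyl group transmetalates and reductive elimination forms C8a–C8. The closest known reactions are the chiral phosphoric acid-catalysed allylboration of aldehydes with allylic 1,1-diboronates, which gives (Z)-δ-boryl anti-homoallylic alcohols, the same catalysis with (E)-γ-alkoxyallylboronates, which gives anti-1,2-diol monoethers, and the Suzuki–Miyaura coupling of such alkenylboronates; their union into a one-flask [3+3] annulation of an ortho-iodo formyl heteroarene is what is new. Ring B is closed not by an ionic or radical cyclisation but by intramolecular C(sp2)–C(sp2) coupling, reductive elimination from a seven-membered palladacycle giving the six-membered ring with its cis C7=C8 bond. C5 is set by the catalyst, the (R)-acid directing attack on the Re face of the formyl group (5S), and C6 by the E geometry of the silyl enol ether, which sits equatorial in the chair and gives the anti adduct, that is the cis-5,6 relationship (6R). The step needs Z geometry at C7=C8, secured by the α-boryl group taking the pseudo-axial position away from the pinacol methyl groups, and chemoselectivity, secured by consuming the aldehyde before palladium and base are added and by the vinylogous acyl iodide character of C8a–I, which makes oxidative addition fast under mild aqueous base.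

Step 8
Reactants: 19 bis-silyl dihydrochromenone
Product: 20 (5S,6R)-5,6-dihydroxy-2-[2-(3-hydroxy-4-methoxyphenyl)ethyl]-5,6-dihydro-4H-chromen-4-one
Conditions: TBAF, AcOH, THF, 0 °C
Reagents that add atoms: none
Why: Fluoride-mediated desilylation removes both silyl ethers under buffered conditions that avoid the acid-promoted dehydration (aromatisation) to which a cis-dihydrodiol is prone.

Step 9
Reactants: 20 diene diol
Product: 21 (5S,6S,7S,8S)-7,8-epoxy-5,6-dihydroxy-2-[2-(3-hydroxy-4-methoxyphenyl)ethyl]-5,6,7,8-tetrahydro-4H-chromen-4-one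
Conditions: mCPBA, CH2Cl2–aq. phosphate buffer (pH 7.5), 0 °C
Reagents that add atoms: mCPBA, O=C(OO)c1cccc(Cl)c1
Why: Hydroxyl-directed Prilezhaev epoxidation of C7=C8 (the only double bond not in conjugation with the ring carbonyl as an enone), in which hydrogen bonding of the peracid to the allylic C6 hydroxyl delivers oxygen to the face syn to the cis-diol and so sets C7 and C8.

Step 10
Reactants: 21 epoxy diol
Product: 22 (5S,6S,7S,8R)-8-chloro-5,6,7-trihydroxy-2-[2-(3-hydroxy-4-methoxyphenyl)ethyl]-5,6,7,8-tetrahydro-4H-chromen-4-one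
Conditions: LiCl, AcOH, THF, 0 → 20 °C
Reagents that add atoms: lithium chloride, [Li+].[Cl-]
Why: Acid-assisted SN2 opening of the epoxide by chloride with inversion at C8, the carbon activated by the adjacent ring A π-system and remote from the inductively deactivating C6 hydroxyl (distal opening of a 2,3-epoxy alcohol), gives the trans-chlorohydrin with 8R chloride and 7S hydroxyl.

**Compound list**

1 | 3-(3-hydroxy-4-methoxyphenyl)propanoic acid | COc1ccc(CCC(=O)O)cc1O | starting material
2 | tert-butyldimethylsilyl 3-[3-(TBSO)-4-methoxyphenyl]propanoate | COc1ccc(CCC(=O)O[Si](C)(C)C(C)(C)C)cc1O[Si](C)(C)C(C)(C)C | intermediate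
3 | 3-[3-(TBSO)-4-methoxyphenyl]propanoic acid | COc1ccc(CCC(=O)O)cc1O[Si](C)(C)C(C)(C)C | intermediate
4 | Meldrum's acid (2,2-dimethyl-1,3-dioxane-4,6-dione) | CC1(C)OC(=O)CC(=O)O1 | starting material
5 | 5-{3-[3-(TBSO)-4-methoxyphenyl]-1-hydroxypropylidene}-2,2-dimethyl-1,3-dioxane-4,6-dione | CC1(C)OC(=O)C(=C(O)CCc2ccc(OC)c(O[Si](C)(C)C(C)(C)C)c2)C(=O)O1 | intermediate
6 | (E)-3-(dimethylamino)prop-2-enal | CN(C)/C=C/C=O | starting material
7 | 5-[3-(TBSO)-4-methoxyphenyl]-3-oxopent-1-en-1-one (acylketene) | COc1ccc(CCC(=O)C=C=O)cc1O[Si](C)(C)C(C)(C)C | intermediate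
8 | 2-[(dimethylamino)methylidene]-7-[3-(TBSO)-4-methoxyphenyl]-3,5-dioxoheptanal | COc1ccc(CCC(=O)CC(=O)C(C=O)=CN(C)C)cc1O[Si](C)(C)C(C)(C)C | intermediate
9 | 6-{2-[3-(TBSO)-4-methoxyphenyl]ethyl}-4-oxo-4H-pyran-3-carbaldehyde | COc1ccc(CCc2cc(=O)c(C=O)co2)cc1O[Si](C)(C)C(C)(C)C | intermediate
10 | (6-{2-[3-(TBSO)-4-methoxyphenyl]ethyl}-3-formyl-4-oxo-4H-pyran-2-yl)zinc chloride | COc1ccc(CCc2cc(=O)c(C=O)c([Zn]Cl)o2)cc1O[Si](C)(C)C(C)(C)C | intermediate
11 | 6-{2-[3-(TBSO)-4-methoxyphenyl]ethyl}-2-iodo-4-oxo-4H-pyran-3-carbaldehyde | COc1ccc(CCc2cc(=O)c(C=O)c(I)o2)cc1O[Si](C)(C)C(C)(C)C | intermediate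
12 | tris(4,4,5,5-tetramethyl-1,3,2-dioxaborolan-2-yl)methane | C(B1OC(C)(C)C(C)(C)O1)(B1OC(C)(C)C(C)(C)O1)B1OC(C)(C)C(C)(C)O1 | starting material
13 | (tert-butyldimethylsilyloxy)acetaldehyde | CC(C)(C)[Si](C)(C)OCC=O | starting material
14 | lithium tris(Bpin)methanide | [Li]C(B1OC(C)(C)C(C)(C)O1)(B1OC(C)(C)C(C)(C)O1)B1OC(C)(C)C(C)(C)O1 | intermediate
15 | 2,2'-[3-(TBSO)prop-1-ene-1,1-diyl]bis(4,4,5,5-tetramethyl-1,3,2-dioxaborolane) | CC(C)(C)[Si](C)(C)OCC=C(B1OC(C)(C)C(C)(C)O1)B1OC(C)(C)C(C)(C)O1 | intermediate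
16 | 2,2'-[(2E)-3-(TBSO)prop-2-ene-1,1-diyl]bis(4,4,5,5-tetramethyl-1,3,2-dioxaborolane) | CC(C)(C)[Si](C)(C)O/C=C/C(B1OC(C)(C)C(C)(C)O1)B1OC(C)(C)C(C)(C)O1 | intermediate
17 | 3-[(1S,2R,3Z)-2-(TBSO)-1-(Bpin-oxy)-4-(Bpin)but-3-en-1-yl]-6-{2-[3-(TBSO)-4-methoxyphenyl]ethyl}-2-iodo-4H-pyran-4-one | COc1ccc(CCc2cc(=O)c(c(I)o2)[C@H](OB3OC(C)(C)C(C)(C)O3)[C@H](O[Si](C)(C)C(C)(C)C)/C=C\B4OC(C)(C)C(C)(C)O4)cc1O[Si](C)(C)C(C)(C)C | intermediate
18 | 3-[(1S,2R,3Z)-2-(TBSO)-1-hydroxy-4-(Bpin)but-3-en-1-yl]-6-{2-[3-(TBSO)-4-methoxyphenyl]ethyl}-2-iodo-4H-pyran-4-one | COc1ccc(CCc2cc(=O)c(c(I)o2)[C@H](O)[C@H](O[Si](C)(C)C(C)(C)C)/C=C\B3OC(C)(C)C(C)(C)O3)cc1O[Si](C)(C)C(C)(C)C | intermediate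
19 | (5S,6R)-6-(TBSO)-2-{2-[3-(TBSO)-4-methoxyphenyl]ethyl}-5-hydroxy-5,6-dihydro-4H-chromen-4-one | COc1ccc(CCc2cc(=O)c3c(o2)C=C[C@@H](O[Si](C)(C)C(C)(C)C)[C@H]3O)cc1O[Si](C)(C)C(C)(C)C | intermediate
20 | (5S,6R)-5,6-dihydroxy-2-[2-(3-hydroxy-4-methoxyphenyl)ethyl]-5,6-dihydro-4H-chromen-4-one | COc1ccc(CCc2cc(=O)c3c(o2)C=C[C@@H](O)[C@H]3O)cc1O | intermediate
21 | (5S,6S,7S,8S)-7,8-epoxy-5,6-dihydroxy-2-[2-(3-hydroxy-4-methoxyphenyl)ethyl]-5,6,7,8-tetrahydro-4H-chromen-4-one | COc1ccc(CCc2cc(=O)c3c(o2)[C@H]4O[C@H]4[C@@H](O)[C@H]3O)cc1O | intermediate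
22 | (5S,6S,7S,8R)-8-chloro-5,6,7-trihydroxy-2-[2-(3-hydroxy-4-methoxyphenyl)ethyl]-5,6,7,8-tetrahydro-4H-chromen-4-one | COc1ccc(CCc2cc(=O)c3c(o2)[C@H](Cl)[C@@H](O)[C@@H](O)[C@H]3O)cc1O | target

**Step count and risks**

Total step count: 10. Longest linear sequence: 8 steps (steps 1, 2, 3, 4, 7, 8, 9, 10); steps 5 and 6 prepare the reagent.

Steps most likely to fail:

Step 7 (Proposed new method). What may go wrong: insufficient facial or anti/syn control in the allylboration of the doubly ortho-substituted aldehyde, formation of the E-alkenylboronate, which cannot reach C8a, or hydrolysis of the C8a–I bond and protodeboronation before ring closure. The fallback uses known reactions only, sets out from 13 and 11 and returns at 19. Boron–Wittig olefination of 13 with lithiated bis(Bpin)methane should give the (E)-alkenylboronate 2-[(1E)-3-(TBSO)prop-1-en-1-yl]-4,4,5,5-tetramethyl-1,3,2-dioxaborolane F1. Its iridium-catalysed transposition ([Ir(cod)(PPh2Me)2]PF6) should give the (E)-γ-silyloxyallylboronate F2. Suzuki–Miyaura vinylation of 11 (vinyl-Bpin, Pd(PPh3)4, K3PO4) should give the vinyl aldehyde F3. (R)-TRIP-catalysed allylboration of F3 with F2 should give the anti diene alcohol F4. Ring-closing metathesis (second-generation Hoveyda–Grubbs catalyst) then forms C7=C8 and gives 19. This detour does not need 16.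

Step 6. What may go wrong: slow turnover on the trisubstituted diborylalkene, or erosion of the E geometry of the enol ether. The fallback sets out from 15 and returns at 19. Nickel hydride transposition (NiCl2(dppb), LiBHEt3), which is Z-selective for allyl silyl ethers, should give the (Z)-isomer of 16, F5. Annulation of F5 with 11 as in step 7, but with (S)-TRIP, should give the 5,6-trans compound (5R,6R)-6-(TBSO)-2-{2-[3-(TBSO)-4-methoxyphenyl]ethyl}-5-hydroxy-5,6-dihydro-4H-chromen-4-one F6, in which C6 is already correct. Mitsunobu inversion at C5 (4-nitrobenzoic acid, PPh3, DIAD) should give the (5S,6R) 4-nitrobenzoate F7, and brief methanolysis (K2CO3, MeOH, 0 °C) returns 19; a phenol silyl ether lost here would be removed in step 8 anyway. Should neither transposition catalyst turn over 15, the detour given for step 7 applies.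

Step 9. What may go wrong: weak hydrogen-bond delivery in the polar medium needed to dissolve the triol, giving poor facial selectivity, or acid-promoted opening of the epoxide and dehydration of the diol. The fallback sets out from 19 and returns at 21; it obtains the same face by steric control and anti opening instead of hydroxyl delivery. NBS in aqueous DME should form the bromonium ion on the face opposite the C6 silyl ether, and water should open it anti to give the bromohydrin (5S,6S,7S,8R)-7-bromo-6-(TBSO)-2-{2-[3-(TBSO)-4-methoxyphenyl]ethyl}-5,8-dihydroxy-5,6,7,8-tetrahydro-4H-chromen-4-one F8 (either regioisomer serves). K2CO3 in acetone should close it to the silyl-protected epoxide syn to the oxygen substituents, F9, and TBAF/AcOH then gives 21.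

Further compounds
F1 | step 7 | 2-[(1E)-3-(TBSO)prop-1-en-1-yl]-4,4,5,5-tetramethyl-1,3,2-dioxaborolane | CC(C)(C)[Si](C)(C)OC/C=C/B1OC(C)(C)C(C)(C)O1
F2 | step 7 | 2-[(2E)-3-(TBSO)prop-2-en-1-yl]-4,4,5,5-tetramethyl-1,3,2-dioxaborolane | CC(C)(C)[Si](C)(C)O/C=C/CB1OC(C)(C)C(C)(C)O1
F3 | step 7 | 6-{2-[3-(TBSO)-4-methoxyphenyl]ethyl}-2-ethenyl-4-oxo-4H-pyran-3-carbaldehyde | COc1ccc(CCc2cc(=O)c(C=O)c(C=C)o2)cc1O[Si](C)(C)C(C)(C)C
F4 | step 7 | 3-[(1S,2R)-2-(TBSO)-1-hydroxybut-3-en-1-yl]-6-{2-[3-(TBSO)-4-methoxyphenyl]ethyl}-2-ethenyl-4H-pyran-4-one | COc1ccc(CCc2cc(=O)c(c(C=C)o2)[C@H](O)[C@H](O[Si](C)(C)C(C)(C)C)C=C)cc1O[Si](C)(C)C(C)(C)C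
F5 | step 6 | 2,2'-[(2Z)-3-(TBSO)prop-2-ene-1,1-diyl]bis(4,4,5,5-tetramethyl-1,3,2-dioxaborolane) | CC(C)(C)[Si](C)(C)O/C=C\C(B1OC(C)(C)C(C)(C)O1)B1OC(C)(C)C(C)(C)O1
F6 | step 6 | (5R,6R)-6-(TBSO)-2-{2-[3-(TBSO)-4-methoxyphenyl]ethyl}-5-hydroxy-5,6-dihydro-4H-chromen-4-one | COc1ccc(CCc2cc(=O)c3c(o2)C=C[C@@H](O[Si](C)(C)C(C)(C)C)[C@@H]3O)cc1O[Si](C)(C)C(C)(C)C
F7 | step 6 | (5S,6R)-6-(TBSO)-2-{2-[3-(TBSO)-4-methoxyphenyl]ethyl}-4-oxo-5,6-dihydro-4H-chromen-5-yl 4-nitrobenzoate | COc1ccc(CCc2cc(=O)c3c(o2)C=C[C@@H](O[Si](C)(C)C(C)(C)C)[C@H]3OC(=O)c4ccc(cc4)[N+](=O)[O-])cc1O[Si](C)(C)C(C)(C)C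
F8 | step 9 | (5S,6S,7S,8R)-7-bromo-6-(TBSO)-2-{2-[3-(TBSO)-4-methoxyphenyl]ethyl}-5,8-dihydroxy-5,6,7,8-tetrahydro-4H-chromen-4-one | COc1ccc(CCc2cc(=O)c3c(o2)[C@@H](O)[C@H](Br)[C@@H](O[Si](C)(C)C(C)(C)C)[C@H]3O)cc1O[Si](C)(C)C(C)(C)C
F9 | step 9 | (5S,6S,7R,8S)-7,8-epoxy-6-(TBSO)-2-{2-[3-(TBSO)-4-methoxyphenyl]ethyl}-5-hydroxy-5,6,7,8-tetrahydro-4H-chromen-4-one | COc1ccc(CCc2cc(=O)c3c(o2)[C@H]4O[C@H]4[C@@H](O[Si](C)(C)C(C)(C)C)[C@H]3O)cc1O[Si](C)(C)C(C)(C)C
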